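## Retrosynthetic overview

- The target is opened to a linear (S)-δ-hydroxy-β-diketo-dioxinone. The C2–O bond is already in place, and both ring C and ring A are closed from this chain in one flask.
- Ring order: ring B is bought as 4-hydroxybenzaldehyde. Ring C closes first (hydroxy-diketone to dihydropyranone), ring A second (dioxinone to acylketene, ring closure, aromatisation), in the same pot.
- The linear precursor comes from a Claisen union of the dianion of a keto-dioxinone with an (S)-β-hydroxy thioester.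
- The thioester comes from a catalytic asymmetric Mukaiyama aldol on 4-(geranyloxy)benzaldehyde, which sets the only stereocentre.
- Feedstocks: 4-hydroxybenzaldehyde, geranyl bromide, S-tert-butyl thioacetate, 2,2,6-trimethyl-4H-1,3-dioxin-4-one, acetyl chloride.

Assumption: the target is read as the (2S)-flavanone with an (E)-geranyl ether ("geranyloxy" = [(2E)-3,7-dimethylocta-2,6-dien-1-yl]oxy), and lithium or potassium salts of a numbered compound are treated as the same compound.

## Route

Step 1
Reactants: 1 4-hydroxybenzaldehyde; 2 geranyl bromide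
Product: 3 4-(geranyloxy)benzaldehyde
Conditions: K2CO3 (1.5 equiv), acetone, reflux, 6 h
Reagents that add atoms: none
Why: Williamson ether synthesis; the phenoxide displaces the primary allylic bromide by SN2 at oxygen, and the E-alkene is not touched.

Step 2
Reactants: 4 S-tert-butyl thioacetate
Product: 5 1-(tert-butylsulfanyl)-1-(trimethylsilyloxy)ethene
Conditions: LiN(iPr)2 (1.05 equiv), THF, −78 °C; Me3SiCl (1.2 equiv), −78 °C to rt; distil
Reagents that add atoms: chlorotrimethylsilane, C[Si](C)(C)Cl
Why: Kinetic enolate O-silylation; the lithium thioester enolate is trapped on oxygen by the silyl chloride to give the silyl ketene thioacetal needed for the Mukaiyama aldol.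

Step 3
Reactants: 3 4-(geranyloxy)benzaldehyde; 5 1-(tert-butylsulfanyl)-1-(trimethylsilyloxy)ethene
Product: 7 S-tert-butyl (3S)-3-hydroxy-3-[4-(geranyloxy)phenyl]propanethioate, via trimethylsilyl ether 6 (not isolated)
Conditions: (S)-BINOL (20 mol%), Ti(OiPr)4 (20 mol%), 4 Å MS, Et2O, −20 °C, 5 (1.5 equiv); then 10% aq. citric acid, THF, 0 °C
Reagents that add atoms: none
Why: Keck catalytic asymmetric Mukaiyama aldol; the (S)-BINOL–Ti(OiPr)4 Lewis acid exposes the Si face of the aldehyde (same facial sense as Ti–BINOL allylation with the (S)-ligand), which sets C3 as (S), the future C2 of the flavanone, and mild aqueous acid frees the alcohol from silyl ether 6 without ionising the benzylic centre (ee and absolute sense are checked here by chiral HPLC and Mosher ester).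

Step 4
Reactants: 8 2,2,6-trimethyl-4H-1,3-dioxin-4-one; 9 acetyl chloride
Product: 10 2,2-dimethyl-6-(2-oxopropyl)-4H-1,3-dioxin-4-one
Conditions: 8 (2.0 equiv), LiN(SiMe3)2 (2.0 equiv), THF, −78 °C, 1 h; 9 (1.0 equiv), −78 °C, 2 h; 1 M HCl
Reagents that add atoms: none
Why: Vinylogous Claisen-type C-acylation; the extended dienolate formed at the 6-methyl group is acylated at that carbon, and the second equivalent of enolate absorbs the more acidic product.

Step 5
Reactants: 10 2,2-dimethyl-6-(2-oxopropyl)-4H-1,3-dioxin-4-one; 7 S-tert-butyl (3S)-3-hydroxy-3-[4-(geranyloxy)phenyl]propanethioate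
Product: 11 6-[(6S)-6-hydroxy-6-[4-(geranyloxy)phenyl]-2,4-dioxohexyl]-2,2-dimethyl-4H-1,3-dioxin-4-one
Conditions: 10 (3.2 equiv), LiN(iPr)2 (6.4 equiv), THF, −78 °C, 1 h; 7 (1.0 equiv), −78 to −40 °C, 3 h; AcOH, −78 °C; short silica plug, used at once
Reagents that add atoms: none
Why: Crossed Claisen condensation of a 1,3-dicarbonyl dianion; the dianion of 10 reacts only at its terminal methyl carbon with the thioester carbonyl, one equivalent being spent on the hydroxyl and one on the acidic product (as in excess-enolate Claisen condensations of unprotected β-hydroxy esters), and the stereocentre survives because its lithium alkoxide neither leaves nor undergoes retro-aldol at low temperature.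

Step 6
Reactants: 11 6-[(6S)-6-hydroxy-6-[4-(geranyloxy)phenyl]-2,4-dioxohexyl]-2,2-dimethyl-4H-1,3-dioxin-4-one
Product: 15 (2S)-5,7-dihydroxy-2-[4-(geranyloxy)phenyl]chroman-4-one, via dihydropyranone 12 (not isolated), via acylketene 13 (not isolated), via cyclohexadienone tautomer 14 (not isolated)
Conditions: PPTS (20 mol%), 4 Å MS, PhMe (0.01 M), 60 °C, 2 h; then 110 °C, 1.5 h
Reagents that add atoms: none
Why: Proposed new method: at 60 °C the δ-hydroxy-1,3-diketone closes by hemiketalisation and dehydration to the 2,3-dihydro-4H-pyran-4-one 12 (ring C, C2–O bond untouched, so configuration is retained; sieves take up the water before any ketene exists); at 110 °C the dioxinone loses acetone by retro-hetero-Diels–Alder to acylketene 13, whose enol is a dienylketene that closes at the nucleophilic vinylogous-ester α-carbon (6π-electrocyclisation or stepwise C-acylation) to 14, which tautomerises to the phloroglucinol ring A; closest known chemistry is the acid cyclodehydration of δ-hydroxy-1,3-diketones to dihydropyranones, dioxinone thermolysis to acylketenes in resorcylate synthesis, and the dienylketene electrocyclisation that ends the Danheiser benzannulation.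

## Compound list

1 | 4-hydroxybenzaldehyde | O=Cc1ccc(O)cc1 | starting material
2 | geranyl bromide, (2E)-1-bromo-3,7-dimethylocta-2,6-diene | CC(C)=CCC/C(C)=C/CBr | starting material
3 | 4-(geranyloxy)benzaldehyde | CC(C)=CCC/C(C)=C/COc1ccc(C=O)cc1 | intermediate
4 | S-tert-butyl thioacetate | CC(=O)SC(C)(C)C | starting material
5 | 1-(tert-butylsulfanyl)-1-(trimethylsilyloxy)ethene | C=C(O[Si](C)(C)C)SC(C)(C)C | intermediate
6 | S-tert-butyl (3S)-3-[4-(geranyloxy)phenyl]-3-(trimethylsilyloxy)propanethioate (not isolated) | CC(C)=CCC/C(C)=C/COc1ccc([C@@H](O[Si](C)(C)C)CC(=O)SC(C)(C)C)cc1 | intermediate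
7 | S-tert-butyl (3S)-3-hydroxy-3-[4-(geranyloxy)phenyl]propanethioate | CC(C)=CCC/C(C)=C/COc1ccc([C@@H](O)CC(=O)SC(C)(C)C)cc1 | intermediate
8 | 2,2,6-trimethyl-4H-1,3-dioxin-4-one | CC1=CC(=O)OC(C)(C)O1 | starting material
9 | acetyl chloride | CC(Cl)=O | starting material
10 | 2,2-dimethyl-6-(2-oxopropyl)-4H-1,3-dioxin-4-one | CC(=O)CC1=CC(=O)OC(C)(C)O1 | intermediate
11 | 6-[(6S)-6-hydroxy-6-[4-(geranyloxy)phenyl]-2,4-dioxohexyl]-2,2-dimethyl-4H-1,3-dioxin-4-one | CC(C)=CCC/C(C)=C/COc1ccc([C@@H](O)CC(=O)CC(=O)CC2=CC(=O)OC(C)(C)O2)cc1 | intermediate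
12 | 6-{[(2S)-2-[4-(geranyloxy)phenyl]-4-oxo-3,4-dihydro-2H-pyran-6-yl]methyl}-2,2-dimethyl-4H-1,3-dioxin-4-one (not isolated) | CC(C)=CCC/C(C)=C/COc1ccc([C@@H]2CC(=O)C=C(CC3=CC(=O)OC(C)(C)O3)O2)cc1 | intermediate
13 | 4-[(2S)-2-[4-(geranyloxy)phenyl]-4-oxo-3,4-dihydro-2H-pyran-6-yl]-3-oxobut-1-en-1-one, the acylketene (not isolated) | CC(C)=CCC/C(C)=C/COc1ccc([C@@H]2CC(=O)C=C(CC(=O)C=C=O)O2)cc1 | intermediate
14 | (2S)-2-[4-(geranyloxy)phenyl]-7-hydroxy-2,3-dihydro-4aH-chromene-4,5-dione, keto tautomer of 15 with C4a unassigned (not isolated) | CC(C)=CCC/C(C)=C/COc1ccc([C@@H]2CC(=O)C3C(=O)C=C(O)C=C3O2)cc1 | intermediate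
15 | (2S)-5,7-dihydroxy-2-[4-(geranyloxy)phenyl]chroman-4-one, CNP0123225.1 | CC(C)=CCC/C(C)=C/COc1ccc([C@@H]2CC(=O)c3c(O)cc(O)cc3O2)cc1 | target

## Step count and risks

Total steps: 6. Longest linear sequence: 4 (steps 1, 3, 5, 6; the branch through step 2 is equally long).

**Step 6 (double ring closure).** The acylketene may be lost to dimers, to the 7-OH of product already formed, or to residual water. Ketene formed before ring C has closed would lead to racemic material through a chalcone-type pathway. The fallback sets out from 12 and comes back at 15. Step 6 is held at 60 °C and 12 is isolated. Heating 12 in toluene with methanol (5 equiv) at 110 °C traps the ketene as methyl 4-[(2S)-2-[4-(geranyloxy)phenyl]-4-oxo-3,4-dihydro-2H-pyran-6-yl]-3-oxobutanoate F1. Mg(OMe)2 in MeOH at 40 °C then closes ring A by a Claisen-mode Dieckmann condensation, in which the dienolate attacks the ester through the pyranone α-carbon, and aromatisation gives 15. The ee is monitored, since base can open the flavanone.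

**Step 5 (Claisen on the unprotected hydroxy thioester).** The dianion may simply deprotonate the thioester, giving low conversion. The fallback sets out from 7 and comes back at 11, replacing the Claisen by aldol addition and oxidation. Et3SiCl and imidazole give S-tert-butyl (3S)-3-[4-(geranyloxy)phenyl]-3-(triethylsilyloxy)propanethioate F2. Reduction with i-Bu2AlH in CH2Cl2 at −78 °C gives (3S)-3-[4-(geranyloxy)phenyl]-3-(triethylsilyloxy)propanal F3. The dianion of 10 adds to this aldehyde to give 6-[(6S)-4-hydroxy-6-[4-(geranyloxy)phenyl]-2-oxo-6-(triethylsilyloxy)hexyl]-2,2-dimethyl-4H-1,3-dioxin-4-one F4 as a mixture of carbinol epimers. Dess–Martin periodinane oxidises it to 6-[(6S)-6-[4-(geranyloxy)phenyl]-2,4-dioxo-6-(triethylsilyloxy)hexyl]-2,2-dimethyl-4H-1,3-dioxin-4-one F5. HF·pyridine in THF at 0 °C removes the silyl group and gives 11.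

**Step 3 (asymmetric aldol on an electron-rich aldehyde).** The rate or ee may be too low. The fallback sets out from 3 and comes back at 11, setting the stereocentre by reduction instead. Ethyl diazoacetate with NbCl5 (5 mol%) in CH2Cl2 homologates the aldehyde (Roskamp reaction) to ethyl 3-[4-(geranyloxy)phenyl]-3-oxopropanoate F6. Transfer hydrogenation with RuCl(p-cymene)[(S,S)-TsDPEN] in HCO2H/Et3N gives ethyl (3S)-3-hydroxy-3-[4-(geranyloxy)phenyl]propanoate F7. This catalyst gives (S)-1-arylethanols and the aryl-over-CH2 priority is the same here; the geranyl alkenes are not reduced. F7 then takes the place of 7 under the step 5 conditions and gives 11.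

## Further compounds

F1 | step 6 | methyl 4-[(2S)-2-[4-(geranyloxy)phenyl]-4-oxo-3,4-dihydro-2H-pyran-6-yl]-3-oxobutanoate | CC(C)=CCC/C(C)=C/COc1ccc([C@@H]2CC(=O)C=C(CC(=O)CC(=O)OC)O2)cc1
F2 | step 5 | S-tert-butyl (3S)-3-[4-(geranyloxy)phenyl]-3-(triethylsilyloxy)propanethioate | CC(C)=CCC/C(C)=C/COc1ccc([C@@H](O[Si](CC)(CC)CC)CC(=O)SC(C)(C)C)cc1
F3 | step 5 | (3S)-3-[4-(geranyloxy)phenyl]-3-(triethylsilyloxy)propanal | CC(C)=CCC/C(C)=C/COc1ccc([C@@H](O[Si](CC)(CC)CC)CC=O)cc1
F4 | step 5 | 6-[(6S)-4-hydroxy-6-[4-(geranyloxy)phenyl]-2-oxo-6-(triethylsilyloxy)hexyl]-2,2-dimethyl-4H-1,3-dioxin-4-one | CC(C)=CCC/C(C)=C/COc1ccc([C@@H](O[Si](CC)(CC)CC)CC(O)CC(=O)CC2=CC(=O)OC(C)(C)O2)cc1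
F5 | step 5 | 6-[(6S)-6-[4-(geranyloxy)phenyl]-2,4-dioxo-6-(triethylsilyloxy)hexyl]-2,2-dimethyl-4H-1,3-dioxin-4-one | CC(C)=CCC/C(C)=C/COc1ccc([C@@H](O[Si](CC)(CC)CC)CC(=O)CC(=O)CC2=CC(=O)OC(C)(C)O2)cc1
F6 | step 3 | ethyl 3-[4-(geranyloxy)phenyl]-3-oxopropanoate | CC(C)=CCC/C(C)=C/COc1ccc(C(=O)CC(=O)OCC)cc1
F7 | step 3 | ethyl (3S)-3-hydroxy-3-[4-(geranyloxy)phenyl]propanoate | CC(C)=CCC/C(C)=C/COc1ccc([C@@H](O)CC(=O)OCC)cc1
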